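Ring A is disconnected at C2–C3. Its C1=C2–C3=O enone is treated as a 2,3-dione minus the enol oxygen, so C2 and C3 are two adjacent carbonyl carbons held between C1H2 and quaternary C4, a pair of like-polarised centres joined by polarity inversion. A carbene-catalysed intramolecular acyloin reaction forms C2–C3 and closes ring A in one operation. Its precursor is a ring B cyclohexene 1,6-dialdehyde carrying the trans C5 (CMe2CHO) and C10 (CH2CHO) arms, the C8=C9 alkene and a 7β-silyloxy group. That oxygen later delivers C11, aryl ether attached, to the β face of C9 by Ireland–Claisen rearrangement. (S)-Carvone provides ring B and the absolute configuration.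

Key step: step 11

Remarks on the chemistry
- Drimane numbering is used throughout (ring B = C5 to C10; ring A = C1 to C5 and C10). α/β refer to the usual drimane drawing. The target is (5S,9S,10R): the C10 methyl is α, and H5, the C7 oxygen of the intermediates and C11 are β. C11 is therefore axial and trans to the C10 methyl, which is why it is delivered intramolecularly from O7.
- Compounds 3, 7, 9, 10 and 11 are drawn as the 8α-methyl epimer; the 8-epimer is carried along because C8 becomes trigonal in 12.
- The hydroperoxide carbon of 11 and C11 of 33 to 35 are epimer mixtures that are destroyed in the same or the next step. Acyloin 20 may contain its 3-epimer and the 2-hydroxy-3-ketone; all give 22.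
- The diketone between acyloin and enone is the 2,3-dione (C2 and C3), which can enolise only towards C1.

Step 1
Reactants: 1 (S)-carvone
Product: 3 (5S,6R)-2,6-dimethyl-5-(prop-1-en-2-yl)cyclohex-2-en-1-one (trans-6-methylcarvone), via cross-conjugated lithium enolate 2 (not isolated)
Conditions: LDA, THF, −78 °C; MeI, −78 → 0 °C
Reagents that add atoms: iodomethane, CI
Why: Kinetic deprotonation at the α′ carbon and SN2 methylation (enolate alkylation) should place the methyl mainly anti to the neighbouring isopropenyl group, and this centre (drimane C8) becomes trigonal in step 5, so both epimers are usable.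

Step 2
Reactants: 4 tert-butyl isobutyrate
Product: 6 1-tert-butoxy-2-methyl-1-(trimethylsilyloxy)prop-1-ene, via ester lithium enolate 5 (not isolated)
Conditions: LDA, THF, −78 °C; TMSCl, −78 °C → rt; distillation
Reagents that add atoms: chlorotrimethylsilane, C[Si](C)(C)Cl
Why: O-silylation of the ester enolate (silyl ketene acetal formation) is standard, and the two identical β-methyl groups leave no geometry issue.

Step 3
Reactants: 3 trans-6-methylcarvone; 6 silyl ketene acetal
Product: 7 tert-butyl 2-methyl-2-[2,4-dimethyl-5-(prop-1-en-2-yl)-3-(trimethylsilyloxy)cyclohex-2-en-1-yl]propanoate (C9(OTMS)=C10 enol ether; 5α side chain; 7β-isopropenyl; 8α-methyl)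
Conditions: Tf2NH (2 mol %), CH2Cl2, −78 °C; Et3N quench
Reagents that add atoms: 1-tert-butoxy-2-methyl-1-(trimethylsilyloxy)prop-1-ene (6), CC(C)=C(OC(C)(C)C)O[Si](C)(C)C
Why: Mukaiyama–Michael addition under silyl Lewis acid catalysis with silyl transfer to the enolate oxygen, in which the nucleophile attacks the enone β-carbon axially and anti to the isopropenyl group two carbons away (as is usual for carvone), sets drimane C5 (side chain α, H5 β) and gives a regiodefined C9=C10 enol ether.

Step 4
Reactants: 7 TMS enol ether; 8 tert-butyl bromoacetate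
Product: 10 tert-butyl 2-[2-(2-tert-butoxy-2-oxoethyl)-2,4-dimethyl-3-oxo-5-(prop-1-en-2-yl)cyclohexyl]-2-methylpropanoate (C9 ketone; 10β-CH2CO2tBu; 10α-CH3; 5α-CMe2CO2tBu; 7β-isopropenyl), via lithium enolate 9 (not isolated)
Conditions: MeLi, THF, 0 °C; DMPU, BrCH2CO2tBu, −78 → 0 °C
Reagents that add atoms: tert-butyl bromoacetate (8), CC(C)(C)OC(=O)CBr
Why: MeLi cleaves the O–Si bond to the regiodefined lithium enolate, whose SN2 reaction with the reactive α-bromo ester (enolate alkylation) should occur anti to the bulky neighbouring C5 side chain and so set quaternary C10 with the two arms trans, while tert-butyl esters resist MeLi and acyl transfer to the enolate.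

Step 5
Reactants: 10 keto diester
Product: 12 tert-butyl 2-[6-(2-tert-butoxy-2-oxoethyl)-4,6-dimethyl-5-oxocyclohex-3-en-1-yl]-2-methylpropanoate (C7=C8(CH3)–C9=O enone), via methoxy hydroperoxide 11 (not isolated)
Conditions: O3, CH2Cl2/MeOH, −78 °C; Cu(OAc)2·H2O, FeSO4·7H2O, −78 °C → rt
Reagents that add atoms: none
Why: Ozonolysis in methanol turns the only alkene into an α-methoxy hydroperoxide, which divalent iron reduces to an alkoxy radical that loses methyl acetate by β-scission, and divalent copper oxidises the C7 radical to the conjugated enone (oxidative dealkenylation, as known for dihydrocarvone), so both C8 epimers converge.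

Step 6
Reactants: 12 enone diester
Product: 13 7β,8β-epoxy ketone diester (8α-methyl)
Conditions: 30% H2O2, NaOH, MeOH, 0 °C
Reagents that add atoms: hydrogen peroxide, OO
Why: In this Weitz–Scheffer nucleophilic epoxidation the hydroperoxide should add to C7 axially and anti to the C5 side chain two carbons away, as in the epoxidation of carvone, so the epoxide is expected on the β face, which sets C7.

Step 7
Reactants: 13 epoxy ketone
Product: 16 tert-butyl 2-[6-(2-tert-butoxy-2-oxoethyl)-3-hydroxy-4,6-dimethylcyclohex-4-en-1-yl]-2-methylpropanoate (7β-OH; C8=C9), via epoxy hydrazone 14 (not isolated), via alkenyldiazene 15 (not isolated)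
Conditions: N2H4·H2O, AcOH (cat.), MeOH, 0 °C → rt
Reagents that add atoms: none
Why: In the Wharton transposition the epoxy hydrazone opens to an alkenyldiazene that loses N2, which moves the alkene to C8=C9 and leaves the C7–O bond and its β configuration intact, and the tert-butyl γ-keto ester should not cyclise with hydrazine to a pyridazinone.

Step 8
Reactants: 16 allylic alcohol
Product: 17 7β-tert-butyldimethylsilyl ether of 16
Conditions: TBSCl, imidazole, DMF, rt → 40 °C
Reagents that add atoms: tert-butyldimethylsilyl chloride, CC(C)(C)[Si](C)(C)Cl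
Why: Standard silylation of a secondary allylic alcohol masks O7 for the hydride and oxidation steps without touching a stereocentre.

Step 9
Reactants: 17 silyl ether diester
Product: 18 2-[3-(tert-butyldimethylsilyloxy)-6-(2-hydroxyethyl)-4,6-dimethylcyclohex-4-en-1-yl]-2-methylpropan-1-ol
Conditions: LiAlH4, THF, reflux; aqueous NaOH work-up
Reagents that add atoms: none
Why: LiAlH4 reduces both tert-butyl esters to primary alcohols (ester reduction), the neopentyl one needing reflux, while the silyl ether and the isolated trisubstituted alkene are inert.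

Step 10
Reactants: 18 diol
Product: 19 2-[3-(tert-butyldimethylsilyloxy)-4,6-dimethyl-6-(2-oxoethyl)cyclohex-4-en-1-yl]-2-methylpropanal (ring B dialdehyde; 5α-CMe2CHO; 10β-CH2CHO; 10α-CH3; 7β-OTBS)
Conditions: Dess–Martin periodinane, CH2Cl2, 0 °C → rt; used at once
Reagents that add atoms: none
Why: Dess–Martin oxidation converts both primary alcohols to aldehydes under near-neutral conditions, and no centre can epimerise because C4 and C10 are quaternary.

Step 11
Reactants: 19 ring B dialdehyde
Product: 20 7β-(tert-butyldimethylsilyloxy)-3α-hydroxy-11-nordrim-8-en-2-one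
Conditions: 3-benzyl-5-(2-hydroxyethyl)-4-methylthiazolium chloride (20 mol %), Et3N, EtOH, 70 °C, 0.02 M, Ar
Reagents that add atoms: none
Why: Deprotonation of the thiazolium salt gives a thiazol-2-ylidene that adds to the unhindered C2 aldehyde and, after proton shift, forms the Breslow enaminol (an acyl anion equivalent), which attacks the C3 aldehyde carbon and then expels the carbene to leave the acyloin. The closest known reaction type is the thiazolium- or triazolium-catalysed intramolecular acyloin (crossed benzoin) cyclisation of dialdehydes and keto aldehydes to five- and six-membered α-hydroxy ketones. Ring A closes in the 6-exo-trig mode, C2 attacking the exocyclic C3=O. The new C3 carbinol centre should arise from a chair-like transition state with the developing hydroxyl equatorial (3α) and can equilibrate through the enediol, but it is erased in step 12, so either epimer serves. The step needs chemoselectivity over which aldehyde becomes the donor, and the quaternary C4 secures it by blocking carbene addition at the neopentyl C3 aldehyde, leaving the CH2-bound C2 aldehyde as the only site for the Breslow intermediate. Aldol attack of C1 on C3 and oligomerisation are held back by the weak amine base and high dilution.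

Step 12
Reactants: 20 acyloin
Product: 22 7β-(tert-butyldimethylsilyloxy)-2-hydroxy-11-nordrima-1,8-dien-3-one (diosphenol), via 2,3-dione 21 (not isolated)
Conditions: Dess–Martin periodinane, CH2Cl2, rt; Et3N (cat.), rt
Reagents that add atoms: none
Why: Dess–Martin oxidation of the α-hydroxy ketone gives the 2,3-dione, which can enolise only towards C1 because C4 is quaternary and therefore settles as the diosphenol, and any 3-epimer or 2-hydroxy-3-ketone in 20 gives the same product.

Step 13
Reactants: 22 diosphenol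
Product: 23 7β-(tert-butyldimethylsilyloxy)-3-oxo-11-nordrima-1,8-dien-2-yl trifluoromethanesulfonate
Conditions: PhNTf2, Et3N, DMAP (cat.), CH2Cl2, 0 °C → rt
Reagents that add atoms: N-phenylbis(trifluoromethanesulfonimide), O=S(=O)(N(c1ccccc1)S(=O)(=O)C(F)(F)F)C(F)(F)F
Why: O-Sulfonylation of the acidic diosphenol hydroxyl (enol triflate formation) fixes the C1=C2 double bond with a leaving group on C2.

Step 14
Reactants: 23 enol triflate
Product: 24 7β-(tert-butyldimethylsilyloxy)-11-nordrima-1,8-dien-3-one
Conditions: Pd(OAc)2 (5 mol %), PPh3 (10 mol %), HCO2H, Et3N, DMF, 60 °C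
Reagents that add atoms: none
Why: In this palladium-catalysed formate hydrogenolysis of an enol triflate, zerovalent palladium inserts into C2–OTf and formate exchange, loss of CO2 and reductive elimination put hydrogen on C2, leaving the C1=C2–C3=O enone without ionising the allylic silyl ether.

Step 15
Reactants: 24 silyl ether enone
Product: 25 7β-hydroxy-11-nordrima-1,8-dien-3-one
Conditions: HF·pyridine, pyridine, THF, 0 °C → rt
Reagents that add atoms: none
Why: Fluoride cleavage of the Si–O bond under buffered acidic conditions (desilylation) frees the 7β-hydroxyl without forming an alkoxide that could add to the enone, which itself has no enolisable hydrogen.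

Step 16
Reactants: 25 allylic alcohol; 26 bromoacetyl bromide
Product: 27 3-oxo-11-nordrima-1,8-dien-7β-yl bromoacetate
Conditions: BrCH2COBr, pyridine, CH2Cl2, 0 °C
Reagents that add atoms: bromoacetyl bromide (26), BrCC(=O)Br
Why: Acylation of the secondary allylic alcohol by the acid bromide with pyridine as base (esterification) proceeds at oxygen with retention at C7.

Step 17
Reactants: 27 bromoacetate; 28 isofraxidin
Product: 30 3-oxo-11-nordrima-1,8-dien-7β-yl [(6,8-dimethoxy-2-oxo-2H-chromen-7-yl)oxy]acetate, via potassium isofraxidinate 29 (not isolated)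
Conditions: K2CO3, acetone, rt
Reagents that add atoms: isofraxidin (28), COc1cc2ccc(=O)oc2c(OC)c1O
Why: In this Williamson ether synthesis the phenoxide of isofraxidin should displace the bromide of the very reactive α-bromo ester by SN2 far faster than it attacks the ester carbonyl or the hindered enone.

Step 18
Reactants: 30 aryloxyacetate
Product: 34 2-[(6,8-dimethoxy-2-oxo-2H-chromen-7-yl)oxy]-2-[(9β)-3-oxo-11-nordrima-1,7-dien-9-yl]acetic acid (the target with CO2H on C11), via lithium enolate 31 (not isolated), via silyl ketene acetal 32 (not isolated), via trimethylsilyl ester 33 (not isolated)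
Conditions: TMSCl, LiHMDS, THF, −78 °C → 50 °C; aqueous citric acid
Reagents that add atoms: none
Why: The only acidic C–H bonds are those of the aryloxyacetate, so LiHMDS with TMSCl gives the silyl ketene acetal, whose Ireland–Claisen [3,3] shift across the pseudoaxial C7–O bond is suprafacial and therefore forms C9–C11 on the β face (anti to the C10 methyl) while moving the alkene to C7=C8, and the C11 configuration does not matter because the carboxyl group is removed next.

Step 19
Reactants: 34 carboxylic acid
Product: 36 7-{[(5S,9S,10R)-3-oxodrima-1,7-dien-11-yl]oxy}-6,8-dimethoxy-2H-chromen-2-one (CNP0330704.1), via Barton ester 35 (not isolated)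
Conditions: N-hydroxypyridine-2-thione, DCC, DMAP (cat.), CH2Cl2, dark, rt; t-BuSH, hν (tungsten lamp), rt
Reagents that add atoms: none
Why: In this Barton reductive decarboxylation the thiohydroxamate ester fragments under visible light to CO2 and an aryloxy-stabilised C11 radical, which should take hydrogen from the thiol faster than it can cyclise or fragment, giving the CH2–OAr ether without touching C9, the enone or the coumarin.

Compound list
1 | (S)-carvone, (5S)-2-methyl-5-(prop-1-en-2-yl)cyclohex-2-en-1-one | C=C(C)[C@H]1CC=C(C)C(=O)C1 | starting material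
2 | lithium α′-enolate of (S)-carvone (O–Li on C1, C1=C6) | C=C(C)[C@H]1CC=C(C)C(O[Li])=C1 | intermediate
3 | (5S,6R)-2,6-dimethyl-5-(prop-1-en-2-yl)cyclohex-2-en-1-one (trans-6-methylcarvone) | C=C(C)[C@H]1CC=C(C)C(=O)[C@@H]1C | intermediate
4 | tert-butyl isobutyrate | CC(C)C(=O)OC(C)(C)C | starting material
5 | lithium enolate of tert-butyl isobutyrate | CC(C)=C(O[Li])OC(C)(C)C | intermediate
6 | 1-tert-butoxy-2-methyl-1-(trimethylsilyloxy)prop-1-ene | CC(C)=C(OC(C)(C)C)O[Si](C)(C)C | intermediate
7 | tert-butyl 2-methyl-2-[2,4-dimethyl-5-(prop-1-en-2-yl)-3-(trimethylsilyloxy)cyclohex-2-en-1-yl]propanoate; C9(OTMS)=C10, 5α side chain, 7β-isopropenyl, 8α-methyl | CC1=C(O[Si](C)(C)C)[C@H](C)[C@@H](C(C)=C)C[C@@H]1C(C)(C)C(=O)OC(C)(C)C | intermediate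
8 | tert-butyl bromoacetate | CC(C)(C)OC(=O)CBr | starting material
9 | lithium enolate corresponding to 7 (O–Li in place of O–SiMe3) | CC1=C(O[Li])[C@H](C)[C@@H](C(C)=C)C[C@@H]1C(C)(C)C(=O)OC(C)(C)C | intermediate
10 | tert-butyl 2-[2-(2-tert-butoxy-2-oxoethyl)-2,4-dimethyl-3-oxo-5-(prop-1-en-2-yl)cyclohexyl]-2-methylpropanoate; C9 ketone, 10β-CH2CO2tBu, 10α-CH3, 5α-CMe2CO2tBu, 7β-isopropenyl, 8α-CH3 | O=C1[C@H](C)[C@@H](C(C)=C)C[C@H](C(C)(C)C(=O)OC(C)(C)C)[C@@]1(C)CC(=O)OC(C)(C)C | intermediate
11 | as 10 with 7β-C(CH3)(OCH3)OOH in place of isopropenyl (methoxy hydroperoxide) | O=C1[C@H](C)[C@@H](C(C)(OC)OO)C[C@H](C(C)(C)C(=O)OC(C)(C)C)[C@@]1(C)CC(=O)OC(C)(C)C | intermediate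
12 | tert-butyl 2-[6-(2-tert-butoxy-2-oxoethyl)-4,6-dimethyl-5-oxocyclohex-3-en-1-yl]-2-methylpropanoate; C7=C8(CH3)–C9=O, arms trans | O=C1C(C)=CC[C@H](C(C)(C)C(=O)OC(C)(C)C)[C@@]1(C)CC(=O)OC(C)(C)C | intermediate
13 | 7β,8β-epoxide of 12 (epoxy ketone, 8α-CH3) | O=C1[C@@]2(C)O[C@H]2C[C@H](C(C)(C)C(=O)OC(C)(C)C)[C@@]1(C)CC(=O)OC(C)(C)C | intermediate
14 | C9 hydrazone of 13 | NN=C1[C@@]2(C)O[C@H]2C[C@H](C(C)(C)C(=O)OC(C)(C)C)[C@@]1(C)CC(=O)OC(C)(C)C | intermediate
15 | alkenyldiazene: C8=C9 with N=NH on C9, 7β-OH | N=NC1=C(C)[C@@H](O)C[C@H](C(C)(C)C(=O)OC(C)(C)C)[C@@]1(C)CC(=O)OC(C)(C)C | intermediate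
16 | tert-butyl 2-[6-(2-tert-butoxy-2-oxoethyl)-3-hydroxy-4,6-dimethylcyclohex-4-en-1-yl]-2-methylpropanoate; 7β-OH, C8=C9 | C1=C(C)[C@@H](O)C[C@H](C(C)(C)C(=O)OC(C)(C)C)[C@@]1(C)CC(=O)OC(C)(C)C | intermediate
17 | 7β-tert-butyldimethylsilyl ether of 16 | C1=C(C)[C@@H](O[Si](C)(C)C(C)(C)C)C[C@H](C(C)(C)C(=O)OC(C)(C)C)[C@@]1(C)CC(=O)OC(C)(C)C | intermediate
18 | 2-[3-(tert-butyldimethylsilyloxy)-6-(2-hydroxyethyl)-4,6-dimethylcyclohex-4-en-1-yl]-2-methylpropan-1-ol | C1=C(C)[C@@H](O[Si](C)(C)C(C)(C)C)C[C@H](C(C)(C)CO)[C@@]1(C)CCO | intermediate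
19 | 2-[3-(tert-butyldimethylsilyloxy)-4,6-dimethyl-6-(2-oxoethyl)cyclohex-4-en-1-yl]-2-methylpropanal; key-step precursor | C1=C(C)[C@@H](O[Si](C)(C)C(C)(C)C)C[C@H](C(C)(C)C=O)[C@@]1(C)CC=O | intermediate
20 | 7β-(tert-butyldimethylsilyloxy)-3α-hydroxy-11-nordrim-8-en-2-one; key-step product | C1=C(C)[C@@H](O[Si](C)(C)C(C)(C)C)C[C@@H]2C(C)(C)[C@H](O)C(=O)C[C@]21C | intermediate
21 | 7β-(tert-butyldimethylsilyloxy)-11-nordrim-8-ene-2,3-dione | C1=C(C)[C@@H](O[Si](C)(C)C(C)(C)C)C[C@@H]2C(C)(C)C(=O)C(=O)C[C@]21C | intermediate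
22 | 7β-(tert-butyldimethylsilyloxy)-2-hydroxy-11-nordrima-1,8-dien-3-one | C1=C(C)[C@@H](O[Si](C)(C)C(C)(C)C)C[C@@H]2C(C)(C)C(=O)C(O)=C[C@]21C | intermediate
23 | 7β-(tert-butyldimethylsilyloxy)-3-oxo-11-nordrima-1,8-dien-2-yl triflate | C1=C(C)[C@@H](O[Si](C)(C)C(C)(C)C)C[C@@H]2C(C)(C)C(=O)C(OS(=O)(=O)C(F)(F)F)=C[C@]21C | intermediate
24 | 7β-(tert-butyldimethylsilyloxy)-11-nordrima-1,8-dien-3-one | C1=C(C)[C@@H](O[Si](C)(C)C(C)(C)C)C[C@@H]2C(C)(C)C(=O)C=C[C@]21C | intermediate
25 | 7β-hydroxy-11-nordrima-1,8-dien-3-one | C1=C(C)[C@@H](O)C[C@@H]2C(C)(C)C(=O)C=C[C@]21C | intermediate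
26 | bromoacetyl bromide | BrCC(=O)Br | starting material
27 | 3-oxo-11-nordrima-1,8-dien-7β-yl bromoacetate | C1=C(C)[C@@H](OC(=O)CBr)C[C@@H]2C(C)(C)C(=O)C=C[C@]21C | intermediate
28 | isofraxidin, 7-hydroxy-6,8-dimethoxy-2H-chromen-2-one | COc1cc2ccc(=O)oc2c(OC)c1O | starting material
29 | potassium isofraxidinate | COc1cc2ccc(=O)oc2c(OC)c1[O-].[K+] | intermediate
30 | 3-oxo-11-nordrima-1,8-dien-7β-yl [(6,8-dimethoxy-2-oxo-2H-chromen-7-yl)oxy]acetate | C1=C(C)[C@@H](OC(=O)COc3c(OC)cc4ccc(=O)oc4c3OC)C[C@@H]2C(C)(C)C(=O)C=C[C@]21C | intermediate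
31 | lithium enolate of 30 (O–Li cis to the aryloxy group) | C1=C(C)[C@@H](O/C(O[Li])=C/Oc3c(OC)cc4ccc(=O)oc4c3OC)C[C@@H]2C(C)(C)C(=O)C=C[C@]21C | intermediate
32 | trimethylsilyl ketene acetal of 30 | C1=C(C)[C@@H](O/C(O[Si](C)(C)C)=C/Oc3c(OC)cc4ccc(=O)oc4c3OC)C[C@@H]2C(C)(C)C(=O)C=C[C@]21C | intermediate
33 | trimethylsilyl ester of 34 | COc1cc2ccc(=O)oc2c(OC)c1OC(C(=O)O[Si](C)(C)C)[C@H]1C(C)=CC[C@@H]2C(C)(C)C(=O)C=C[C@]21C | intermediate
34 | 2-[(6,8-dimethoxy-2-oxo-2H-chromen-7-yl)oxy]-2-[(9β)-3-oxo-11-nordrima-1,7-dien-9-yl]acetic acid | COc1cc2ccc(=O)oc2c(OC)c1OC(C(=O)O)[C@H]1C(C)=CC[C@@H]2C(C)(C)C(=O)C=C[C@]21C | intermediate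
35 | 2-thioxopyridin-1(2H)-yl ester of 34 (Barton ester) | COc1cc2ccc(=O)oc2c(OC)c1OC(C(=O)On3ccccc3=S)[C@H]1C(C)=CC[C@@H]2C(C)(C)C(=O)C=C[C@]21C | intermediate
36 | 7-{[(5S,9S,10R)-3-oxodrima-1,7-dien-11-yl]oxy}-6,8-dimethoxy-2H-chromen-2-one | COc1cc2ccc(=O)oc2c(OC)c1OC[C@H]1C(C)=CC[C@@H]2C(C)(C)C(=O)C=C[C@]21C | target

Total step count: 19. Longest linear sequence: 18 steps (step 1, then steps 3 to 19, from (S)-carvone); step 2 is a one-step side branch.

Steps most likely to fail

1. Step 11. The C1 enolate of the donor aldehyde may add to the C3 aldehyde (intramolecular aldol to a five-membered ring) before the Breslow intermediate forms, or the neopentyl aldehyde may resist attack so that oligomerisation takes over. Fallback: the same C2–C3 bond is made reductively instead of by umpolung. Setting out from dialdehyde 19, SmI2 in THF/t-BuOH (−78 °C → rt) should effect a pinacol cyclisation to the cis-2,3-diol F1. Double Swern oxidation (DMSO, (COCl)2, Et3N) would then give dione 21, which tautomerises, so the route is rejoined at diosphenol 22.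

2. Step 4. C-Alkylation at the tetrasubstituted enolate carbon, next to the neopentyl C5 centre, may be outrun by O-alkylation or by proton transfer from the product followed by alkylation at C8. Fallback: the SN2 step is replaced by a much less demanding carbonyl addition. Setting out from enol ether 7, enolate 9 (MeLi, THF) is treated with tert-butyl glyoxylate at −78 °C (aldol addition, again anti to the C5 side chain) and the aldolate is capped in the flask with Ac2O to give the α-acetoxy ester F2. SmI2 (THF/HMPA, MeOH, −78 °C) then removes the acetoxy group next to the ester, and the route is rejoined at keto diester 10.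

3. Step 18. The silazide base may attack the coumarin lactone, or the aryloxy enolate may fragment before it is silylated, and the [3,3] shift must form a bond next to quaternary C10. Fallback: the coumarin is kept out of the rearrangement and the aryl ether is made afterwards. Setting out from alcohol 25, esterification with (4-methoxybenzyloxy)acetic acid (DCC, DMAP) gives the glycolate ester F3. Ireland–Claisen rearrangement (LiHMDS, TMSCl, THF, −78 → 50 °C) gives the acid F4, and Barton decarboxylation as in step 19 gives the C11 p-methoxybenzyl ether F5. DDQ (CH2Cl2, pH 7 buffer) frees the 9β-hydroxymethyl compound F6. Mitsunobu etherification with isofraxidin 28 (PPh3, DIAD, toluene) then rejoins the route at target 36.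

Further compounds
F1 | step 11 | 7β-(tert-butyldimethylsilyloxy)-11-nordrim-8-ene-2,3-diol (cis-diol, carbinol configurations left open because both are oxidised) | C1=C(C)[C@@H](O[Si](C)(C)C(C)(C)C)C[C@@H]2C(C)(C)C(O)C(O)C[C@]21C
F2 | step 4 | tert-butyl 2-acetoxy-2-[C10]-acetate analogue of 10 (acetoxy group on C1, epimer mixture) | O=C1[C@H](C)[C@@H](C(C)=C)C[C@H](C(C)(C)C(=O)OC(C)(C)C)[C@@]1(C)C(OC(C)=O)C(=O)OC(C)(C)C
F3 | step 18 | 3-oxo-11-nordrima-1,8-dien-7β-yl (4-methoxybenzyloxy)acetate | C1=C(C)[C@@H](OC(=O)COCc3ccc(OC)cc3)C[C@@H]2C(C)(C)C(=O)C=C[C@]21C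
F4 | step 18 | 2-(4-methoxybenzyloxy)-2-[(9β)-3-oxo-11-nordrima-1,7-dien-9-yl]acetic acid (C11 epimer mixture) | COc1ccc(COC(C(=O)O)[C@H]2C(C)=CC[C@@H]3C(C)(C)C(=O)C=C[C@]32C)cc1
F5 | step 18 | (5S,9S,10R)-11-(4-methoxybenzyloxy)drima-1,7-dien-3-one | COc1ccc(COC[C@H]2C(C)=CC[C@@H]3C(C)(C)C(=O)C=C[C@]32C)cc1
F6 | step 18 | (5S,9S,10R)-11-hydroxydrima-1,7-dien-3-one | OC[C@H]1C(C)=CC[C@@H]2C(C)(C)C(=O)C=C[C@]21C
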